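The runs were computed with made-up constants; noise was put on by code.

Over 4.0 min, L falls to 81% in the west run and 86% in the south-west run, so I freeze [L] and treat each run as one steady rate, the pseudo-first-order view.

in all of them: Q 82 mM (held)

| charge | L | remark | time |
|---|---|---|---|
| west | 0.34 M | run made earlier |  |
| south-west | 0.75 M | run made earlier |  |
| flask | 0.50 M |  | 4.0 min |

- west (time / min: E / %, L / %): 0.833: 1, 98; 1.50: 6, 94; 2.50: 11, 88; 3.00: 10, 86; 4.00: 16, 81
- south-west (time / min: E / %, L / %): 0.333: 0, 97; 1.00: 4, 98; 2.00: 6, 93; 3.00: 8, 94; 4.00: 12, 86

(standard deviation of a reading: 1.5 percentage points)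

- what was read earlier has a scatter of 1.5 percentage points, one standard deviation
- at the start none of Q is in solution

- Friday's: doubling the transfer coefficient of Q, all else as stated
- Tuesday's: doubling the saturation concentration of Q, all else as stated

- amount of E at 4.0 min, in percent of the L charged
- the change that raises the amount of E at 4.0 min, in percent of the L charged most ("none" if none brings more than 2 percentage points) (Friday's / Tuesday's / none)
- amount of E at 4.0 min, in percent of the L charged, after Tuesday's

Q starts with none dissolved, and I model gas feed and reaction in series, like two resistances. I take the harvest rate r as E made per litre per minute, averaged over 4.0 min, and its reciprocal as A + B/[L], with A the reciprocal of a feed ceiling F. The E column gives r of 0.0136 M/min for the west run and 0.0225 M/min for the south-west run. That gives 18.1 min for B and 0.0492 M/min for F, and this flask comes to 0.01770 M/min, or 14.2%.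

The second way uses the L column, reading what L lost: 0.0161 M/min and 0.0263 M/min. The same reckoning, with 14.8 min for B and 0.0545 M/min for F, gives 0.02084 M/min, or 16.7%.

The two part by 2.5 percentage points. The L way would cheat if L went elsewhere, but E plus L reads 97.0% and 98.0%, and such a sum scatters by 2.1 points. Neither is caught, so I take the midpoint for this flask, 0.01927 M/min, the harvest rate, which gives 15.4%.

In this reckoning, doubling saturation halves both terms, so r doubles, to 30.8% before L loss. Friday's halves A, which is 36.0% of the resistance in this flask, and gives 18.8%. I choose Tuesday's.

The forecast says 13.5% (12% to 15%), below my figure, then Tuesday's with 26%: “Doubling the saturation concentration doubles the driving force and the Q level”.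

The flask gives 15.4%, with L at 84.6% at 4.00 min. Tuesday's wins, at 28.8%, a gain of 13 points against 7.8 points for Friday's, so the forecast held within its tolerance.

    L + X → Z + E (k = 1.82 /M/min)
    Q ⇌ X, rate k2*(csat - [X]) (kL = 0.706 /min)
    X + Z ⇌ G, settled at all times (K = 170 /M)

For this flask, r doubled gives 30.8% against that 28.8%. Carried to the same flask read at 15 min, r of 0.0193 M/min gives 57.8%, and that flask holds 55.4% E.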